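The whole route rests on cutting ring C at C3–C4 and O1–C2. The target offers exactly what this needs: ring A is a phloroglucinol whose O1 sits ortho to an unsubstituted C4 methylene, and C3 next to it is an oxygen-bearing stereocenter. A 2-(tosylmethyl)phenol with two benzyl ethers releases an ortho-quinone methide that is trapped by the chiral enamine of a silyloxyacetaldehyde. In one operation C3–C4 forms, C3 is set as R and ring C closes as a lactol. Oxidation to the lactone, addition of the ring B aryllithium and cis-selective hydride reduction then set C2, followed by desilylation, galloylation and global hydrogenolysis.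

Key step: step 4

Assumption: 1, 5, 11 and 19 are bought as such (19 replaces gallic acid so that no separate benzylation is needed), and 14 is drawn as the open hydroxy ketone, the tautomer expected to dominate over its cyclic hemiketal.

Step 1
Reactants: 1 3,5-bis(benzyloxy)phenol
Product: 2 2,4-bis(benzyloxy)-6-hydroxybenzaldehyde
Conditions: MgCl2, Et3N, (CH2O)n, MeCN, reflux; aq HCl work-up
Reagents that add atoms: paraformaldehyde (formaldehyde), C=O
Why: Magnesium-mediated ortho-formylation (Casnati–Skattebøl reaction): the magnesium phenoxide directs formaldehyde to the ortho carbon and a second formaldehyde oxidises the benzylic alkoxide by hydride transfer, and since both ortho positions of 1 are equivalent a single salicylaldehyde should form.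

Step 2
Reactants: 2 2,4-bis(benzyloxy)-6-hydroxybenzaldehyde
Product: 3 3,5-bis(benzyloxy)-2-(hydroxymethyl)phenol
Conditions: NaBH4, THF/MeOH, 0 °C; neutral work-up, used crude
Reagents that add atoms: none
Why: Borohydride reduction of the aldehyde should give the salicyl alcohol, which is acid-sensitive and is therefore carried on without purification.

Step 3
Reactants: 3 3,5-bis(benzyloxy)-2-(hydroxymethyl)phenol
Product: 4 3,5-bis(benzyloxy)-2-(tosylmethyl)phenol
Conditions: p-TolSO2Na (3 equiv), HCO2H, THF/H2O, rt
Reagents that add atoms: sodium p-toluenesulfinate, Cc1ccc(S(=O)[O-])cc1.[Na+]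
Why: Acid-promoted SN1 sulfonylation: the electron-rich benzylic alcohol ionises to the protonated ortho-quinone methide, and the sulfur of the sulfinate, used in excess to outrun ring A as a nucleophile, traps it to give the sulfone as the thermodynamic product.

Step 4
Reactants: 4 3,5-bis(benzyloxy)-2-(tosylmethyl)phenol; 5 (tert-butyldimethylsilyloxy)acetaldehyde
Product: 9 (3R)-5,7-bis(benzyloxy)-3-(tert-butyldimethylsilyloxy)chroman-2-ol as an anomeric mixture, via ortho-quinone methide 6 (not isolated), via catalyst-bound enamine 7 (not isolated), via open-chain hydroxy aldehyde 8 (not isolated)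
Conditions: 5 (3 equiv), (S)-2-[diphenyl(trimethylsilyloxy)methyl]pyrrolidine (20 mol %), aq Na2CO3 (1.2 equiv), CH2Cl2, 0 °C to rt
Reagents that add atoms: none
Why: Carbonate deprotonates the phenol of 4, whose phenoxide expels p-toluenesulfinate to give the push-pull ortho-quinone methide 6, while the amine condenses with 5 to the E-enamine 7; the enamine α-carbon adds to the exocyclic CH2 of 6 (the future C4), which restores the aromaticity of ring A and forms C3–C4, and hydrolysis of the iminium releases the catalyst and hydroxy aldehyde 8. The closest known reaction type is the aminocatalytic formal [4+2] annulation of aldehydes with ortho-quinone methides generated in situ from 2-(sulfonylmethyl)phenols, which gives chroman-2-ols. Ring C closes by 6-exo-trig hemiacetalisation of the ring A phenol onto the aldehyde carbon (O1–C2), and this closure also masks the aldehyde, so the α-stereocenter is not re-enolised by the amine. C3 is controlled by the catalyst: the diphenyl(silyloxy)methyl group of the (S)-pyrrolidine blocks one face of the s-trans E-enamine, the methide adds to the open face and C3 should form as R, while the lactol carbon is not controlled and is removed as a stereocenter in step 5. The step needs chemoselectivity of the methide for the enamine carbon over ring A carbons, sulfinate and the catalyst nitrogen, and a single mode of ring closure; the excess of 5, the slow biphasic release of the methide and the two benzyl ethers, which stabilise the methide and leave only one free phenol, should secure both.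

Step 5
Reactants: 9 (3R)-5,7-bis(benzyloxy)-3-(tert-butyldimethylsilyloxy)chroman-2-ol
Product: 10 (3R)-5,7-bis(benzyloxy)-3-(tert-butyldimethylsilyloxy)chroman-2-one
Conditions: Dess–Martin periodinane, CH2Cl2, 0 °C to rt
Reagents that add atoms: none
Why: Dess–Martin oxidation of the lactol to the lactone under non-basic conditions erases the uncontrolled anomeric centre without touching the α-silyloxy stereocenter at C3.

Step 6
Reactants: 11 5-bromo-2-methoxyphenol
Product: 12 2-(benzyloxy)-4-bromo-1-methoxybenzene
Conditions: BnBr, K2CO3, DMF, rt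
Reagents that add atoms: benzyl bromide, BrCc1ccccc1
Why: Williamson ether synthesis on the phenoxide protects the ring B phenol with the same group as all other phenols.

Step 7
Reactants: 10 (3R)-5,7-bis(benzyloxy)-3-(tert-butyldimethylsilyloxy)chroman-2-one; 12 2-(benzyloxy)-4-bromo-1-methoxybenzene
Product: 14 (2R)-3-[2,4-bis(benzyloxy)-6-hydroxyphenyl]-1-[3-(benzyloxy)-4-methoxyphenyl]-2-(tert-butyldimethylsilyloxy)propan-1-one, via 3-benzyloxy-4-methoxyphenyllithium 13 (not isolated)
Conditions: 12, n-BuLi (1.05 equiv), THF, −78 °C; then cannulated into 10, THF, −78 °C; aq NH4Cl at −78 °C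
Reagents that add atoms: none
Why: Bromine–lithium exchange and single addition of the aryllithium to the aryl lactone (as in C-aryl glycoside synthesis from lactones): at −78 °C and with one equivalent added to the lactone the tetrahedral lithium alkoxide should persist until the quench, which releases the ketone with C3 unchanged.

Step 8
Reactants: 14 (2R)-3-[2,4-bis(benzyloxy)-6-hydroxyphenyl]-1-[3-(benzyloxy)-4-methoxyphenyl]-2-(tert-butyldimethylsilyloxy)propan-1-one
Product: 17 (2R,3R)-5,7-bis(benzyloxy)-2-[3-(benzyloxy)-4-methoxyphenyl]-3-(tert-butyldimethylsilyloxy)chromane, via cyclic hemiketal 15 (not isolated), via oxocarbenium ion 16 (not isolated)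
Conditions: Et3SiH (3 equiv), TMSOTf (0.2 equiv), CH2Cl2, −78 to −40 °C; Et3N quench
Reagents that add atoms: none
Why: Reductive etherification (ionic hydrogenation): the silyl triflate closes the phenol onto the ketone and ionises the hemiketal to the aryl-stabilised oxocarbenium ion, in which allylic 1,2-strain with the coplanar C2 aryl group holds the C3 silyloxy group pseudoaxial, so that Et3SiH should deliver hydride axially on the face anti to it and place the aryl group equatorial and cis to the C3 oxygen (2R).

Step 9
Reactants: 17 (2R,3R)-5,7-bis(benzyloxy)-2-[3-(benzyloxy)-4-methoxyphenyl]-3-(tert-butyldimethylsilyloxy)chromane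
Product: 18 (2R,3R)-5,7-bis(benzyloxy)-2-[3-(benzyloxy)-4-methoxyphenyl]chroman-3-ol
Conditions: TBAF, THF, 0 °C to rt
Reagents that add atoms: none
Why: Fluoride-mediated cleavage of the silyl ether, driven by the strength of the Si–F bond, frees the C3 alcohol while the benzyl ethers and both stereocenters are unaffected.

Step 10
Reactants: 18 (2R,3R)-5,7-bis(benzyloxy)-2-[3-(benzyloxy)-4-methoxyphenyl]chroman-3-ol; 19 3,4,5-tris(benzyloxy)benzoic acid
Product: 20 (2R,3R)-5,7-bis(benzyloxy)-2-[3-(benzyloxy)-4-methoxyphenyl]chroman-3-yl 3,4,5-tris(benzyloxy)benzoate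
Conditions: DCC, DMAP, CH2Cl2, rt
Reagents that add atoms: none
Why: Steglich esterification: DMAP transfers the acyl group from the O-acylisourea to the hindered axial C3 alcohol with retention at C3.

Step 11
Reactants: 20 (2R,3R)-5,7-bis(benzyloxy)-2-[3-(benzyloxy)-4-methoxyphenyl]chroman-3-yl 3,4,5-tris(benzyloxy)benzoate
Product: 21 4'-O-methylepicatechin-3-O-gallate
Conditions: H2 (1 atm), Pd(OH)2/C, THF/MeOH, rt
Reagents that add atoms: none
Why: Catalytic hydrogenolysis cleaves all six benzyl ethers under neutral conditions that should spare the ester and the C2–O1 bond and avoid base-induced epimerisation at C2.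

Compound list
1 | 3,5-bis(benzyloxy)phenol | Oc1cc(OCc2ccccc2)cc(OCc2ccccc2)c1 | starting material
2 | 2,4-bis(benzyloxy)-6-hydroxybenzaldehyde | O=Cc1c(O)cc(OCc2ccccc2)cc1OCc1ccccc1 | intermediate
3 | 3,5-bis(benzyloxy)-2-(hydroxymethyl)phenol | OCc1c(O)cc(OCc2ccccc2)cc1OCc1ccccc1 | intermediate
4 | 3,5-bis(benzyloxy)-2-(tosylmethyl)phenol | Cc1ccc(S(=O)(=O)Cc2c(O)cc(OCc3ccccc3)cc2OCc2ccccc2)cc1 | intermediate
5 | (tert-butyldimethylsilyloxy)acetaldehyde | O=CCO[Si](C)(C)C(C)(C)C | starting material
6 | 3,5-bis(benzyloxy)-6-methylidenecyclohexa-2,4-dien-1-one (ortho-quinone methide, not isolated) | C=C1C(=O)C=C(OCc2ccccc2)C=C1OCc1ccccc1 | intermediate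
7 | (S)-1-[(E)-2-(tert-butyldimethylsilyloxy)ethenyl]-2-[diphenyl(trimethylsilyloxy)methyl]pyrrolidine (enamine, not isolated) | CC(C)(C)[Si](C)(C)O/C=C/N1CCC[C@H]1C(c1ccccc1)(c1ccccc1)O[Si](C)(C)C | intermediate
8 | (2R)-3-[2,4-bis(benzyloxy)-6-hydroxyphenyl]-2-(tert-butyldimethylsilyloxy)propanal (not isolated) | O=C[C@@H](Cc1c(O)cc(OCc2ccccc2)cc1OCc1ccccc1)O[Si](C)(C)C(C)(C)C | intermediate
9 | (3R)-5,7-bis(benzyloxy)-3-(tert-butyldimethylsilyloxy)chroman-2-ol (anomeric mixture) | OC1Oc2cc(OCc3ccccc3)cc(OCc3ccccc3)c2C[C@H]1O[Si](C)(C)C(C)(C)C | intermediate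
10 | (3R)-5,7-bis(benzyloxy)-3-(tert-butyldimethylsilyloxy)chroman-2-one | O=C1Oc2cc(OCc3ccccc3)cc(OCc3ccccc3)c2C[C@H]1O[Si](C)(C)C(C)(C)C | intermediate
11 | 5-bromo-2-methoxyphenol | COc1ccc(Br)cc1O | starting material
12 | 2-(benzyloxy)-4-bromo-1-methoxybenzene | COc1ccc(Br)cc1OCc1ccccc1 | intermediate
13 | 3-benzyloxy-4-methoxyphenyllithium (not isolated) | COc1ccc([Li])cc1OCc1ccccc1 | intermediate
14 | (2R)-3-[2,4-bis(benzyloxy)-6-hydroxyphenyl]-1-[3-(benzyloxy)-4-methoxyphenyl]-2-(tert-butyldimethylsilyloxy)propan-1-one | COc1ccc(C(=O)[C@@H](Cc2c(O)cc(OCc3ccccc3)cc2OCc2ccccc2)O[Si](C)(C)C(C)(C)C)cc1OCc1ccccc1 | intermediate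
15 | (3R)-5,7-bis(benzyloxy)-2-[3-(benzyloxy)-4-methoxyphenyl]-3-(tert-butyldimethylsilyloxy)chroman-2-ol (cyclic hemiketal, not isolated) | COc1ccc(C2(O)Oc3cc(OCc4ccccc4)cc(OCc4ccccc4)c3C[C@H]2O[Si](C)(C)C(C)(C)C)cc1OCc1ccccc1 | intermediate
16 | (3R)-5,7-bis(benzyloxy)-2-[3-(benzyloxy)-4-methoxyphenyl]-3-(tert-butyldimethylsilyloxy)-3,4-dihydrochromenylium triflate (not isolated) | COc1ccc(C2=[O+]c3cc(OCc4ccccc4)cc(OCc4ccccc4)c3C[C@H]2O[Si](C)(C)C(C)(C)C)cc1OCc1ccccc1.[O-]S(=O)(=O)C(F)(F)F | intermediate
17 | (2R,3R)-5,7-bis(benzyloxy)-2-[3-(benzyloxy)-4-methoxyphenyl]-3-(tert-butyldimethylsilyloxy)chromane | COc1ccc([C@H]2Oc3cc(OCc4ccccc4)cc(OCc4ccccc4)c3C[C@H]2O[Si](C)(C)C(C)(C)C)cc1OCc1ccccc1 | intermediate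
18 | (2R,3R)-5,7-bis(benzyloxy)-2-[3-(benzyloxy)-4-methoxyphenyl]chroman-3-ol | COc1ccc([C@H]2Oc3cc(OCc4ccccc4)cc(OCc4ccccc4)c3C[C@H]2O)cc1OCc1ccccc1 | intermediate
19 | 3,4,5-tris(benzyloxy)benzoic acid | O=C(O)c1cc(OCc2ccccc2)c(OCc2ccccc2)c(OCc2ccccc2)c1 | starting material
20 | (2R,3R)-5,7-bis(benzyloxy)-2-[3-(benzyloxy)-4-methoxyphenyl]chroman-3-yl 3,4,5-tris(benzyloxy)benzoate | COc1ccc([C@H]2Oc3cc(OCc4ccccc4)cc(OCc4ccccc4)c3C[C@H]2OC(=O)c2cc(OCc3ccccc3)c(OCc3ccccc3)c(OCc3ccccc3)c2)cc1OCc1ccccc1 | intermediate
21 | 4'-O-methylepicatechin-3-O-gallate, (2R,3R) | COc1ccc([C@H]2Oc3cc(O)cc(O)c3C[C@H]2OC(=O)c2cc(O)c(O)c(O)c2)cc1O | target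

Total step count: 11. Longest linear sequence: 10 (steps 1 to 5 and 7 to 11; step 6 is the side branch).

Steps most likely to fail

Step 4. The unsubstituted methide may be consumed by carbon alkylation of electron-rich ring A (oligomerisation) or by N-alkylation of the catalyst before the enamine reaches it. Partial reaction through the Z-enamine of the α-silyloxy aldehyde would also lower the facial selectivity at C3. The fallback replaces aminocatalysis by auxiliary control and runs from 4 to 10. The lithium Z-enolate of (S)-4-benzyl-3-[(tert-butyldimethylsilyloxy)acetyl]oxazolidin-2-one F1 is formed with LiHMDS in THF at −78 °C (2.2 equiv); F1 is made from lithiated (S)-4-benzyloxazolidin-2-one and (tert-butyldimethylsilyloxy)acetyl chloride. It is treated with 4: one equivalent forms the phenoxide, which releases the methide on warming to about −20 °C. The second equivalent alkylates the methide on the enolate face anti to the auxiliary benzyl group (Evans-type glycolate alkylation), which should give (S)-4-benzyl-3-[(2R)-3-[2,4-bis(benzyloxy)-6-hydroxyphenyl]-2-(tert-butyldimethylsilyloxy)propanoyl]oxazolidin-2-one F2. The ortho phenoxide of F2 then attacks the exocyclic imide carbonyl (on warming, or with catalytic DBU after work-up) and expels the auxiliary. This gives lactone 10 directly, so the route is rejoined at 10 and step 5 is not needed.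

Step 8. Hydride delivery to the oxocarbenium ion may show poor facial selectivity and give 2,3-trans material. The C3 configuration may be lost through deprotonation of the cation to the enol ether, or the benzylic C2–O1 bond of the product may ionise and be reduced further. The fallback sets C2 by substrate-controlled addition and stereospecific ring closure; it runs from 9 to 17 and bypasses steps 5, 7 and 8. Lactol 9 is treated with excess [3-(benzyloxy)-4-methoxyphenyl]magnesium bromide F3 (from 12 and Mg, THF, −78 to 0 °C). The first equivalent opens the lactol to the phenoxide aldehyde and the second adds to the α-silyloxy aldehyde under Felkin–Anh control. This should give mainly the 1,2-anti product (1S,2R)-3-[2,4-bis(benzyloxy)-6-hydroxyphenyl]-1-[3-(benzyloxy)-4-methoxyphenyl]-2-(tert-butyldimethylsilyloxy)propan-1-ol F4, to be separated from its C1 epimer. Intramolecular Mitsunobu etherification (PPh3, DIAD, THF, 0 °C) then displaces the benzylic hydroxyl by the phenol with inversion and should give the 2,3-cis flavan 17.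

Step 7. The tetrahedral adduct may collapse to the ketone during the addition and take up a second aryllithium, or the lactone may be deprotonated at C3 (racemisation, ketene formation). The fallback uses an acyl donor that cannot over-add and runs from 10 to 14. Lactone 10 is opened with MeNHOMe·HCl and AlMe3 (CH2Cl2, 0 °C) to the Weinreb amide (2R)-3-[2,4-bis(benzyloxy)-6-hydroxyphenyl]-2-(tert-butyldimethylsilyloxy)-N-methoxy-N-methylpropanamide F5. Treatment with 2.2 equivalents of 13 at −78 °C (one equivalent for the phenol) should give a chelated adduct that survives until the quench and then releases ketone 14.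

Further compounds
F1 | step 4 | (S)-4-benzyl-3-[(tert-butyldimethylsilyloxy)acetyl]oxazolidin-2-one | CC(C)(C)[Si](C)(C)OCC(=O)N1[C@@H](Cc2ccccc2)COC1=O
F2 | step 4 | (S)-4-benzyl-3-[(2R)-3-[2,4-bis(benzyloxy)-6-hydroxyphenyl]-2-(tert-butyldimethylsilyloxy)propanoyl]oxazolidin-2-one | O=C([C@@H](Cc1c(O)cc(OCc2ccccc2)cc1OCc1ccccc1)O[Si](C)(C)C(C)(C)C)N1[C@@H](Cc2ccccc2)COC1=O
F3 | step 8 | [3-(benzyloxy)-4-methoxyphenyl]magnesium bromide | COc1ccc([Mg]Br)cc1OCc1ccccc1
F4 | step 8 | (1S,2R)-3-[2,4-bis(benzyloxy)-6-hydroxyphenyl]-1-[3-(benzyloxy)-4-methoxyphenyl]-2-(tert-butyldimethylsilyloxy)propan-1-ol | COc1ccc([C@H](O)[C@@H](Cc2c(O)cc(OCc3ccccc3)cc2OCc2ccccc2)O[Si](C)(C)C(C)(C)C)cc1OCc1ccccc1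
F5 | step 7 | (2R)-3-[2,4-bis(benzyloxy)-6-hydroxyphenyl]-2-(tert-butyldimethylsilyloxy)-N-methoxy-N-methylpropanamide | CON(C)C(=O)[C@@H](Cc1c(O)cc(OCc2ccccc2)cc1OCc1ccccc1)O[Si](C)(C)C(C)(C)C
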